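**Retrosynthetic overview**
- The two imide C–N bonds are cut last: the target goes back to the centrosymmetric 2,4-diarylcyclobutane-1,3-dicarboxylic acid and two molecules of intact 5,6-dihydropyridin-2(1H)-one.
- In the cyclobutane each aryl group is cis to the carbonyl group on one neighbouring ring carbon and trans to the one on the other. The two cis pairs are bought as the C3–C4 bonds of two coumarins, and the two ring bonds across which aryl and carbonyl are trans (C3–C4′ and C4–C3′) are made together in an anti head-to-tail [2+2] photodimerization.
- Enabling feature: a cis aryl/carbonyl pair on adjacent cyclobutane carbons can be closed, through one extra oxygen ortho on the aryl ring, into a six-membered lactone (O1–C2(=O)–C3–C4–C4a–C8a of a chromen-2-one). This ring locks the cinnamoyl C3=C4 bond as Z and is present in the commercial coumarin scoparone (6,7-dimethoxycoumarin).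
- The temporary lactones are then opened with allyl alcohol, and the extra phenolic oxygens are excised as triflates by palladium/formate, which frees the two acids in the same operation.
- Ring order: lactone rings (bought) → cyclobutane (step 1) → lactones opened (step 2) → dihydropyridinone rings attached intact (step 4).

Key step: step 1

Assumption (remark on the chemistry): scoparone is taken to crystallize with β-cyclodextrin as a 2:2 inclusion complex whose two guests are antiparallel with their C3=C4 bonds in contact, as other substituted coumarins do; the target is centrosymmetric and achiral, so only relative configuration has to be controlled.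

**Step 1**
Reactants: 1 scoparone (6,7-dimethoxy-2H-chromen-2-one), two molecules
Product: 2 anti head-to-tail cyclobutane dimer of 1 (centrosymmetric bis-lactone; both lactone rings cis-fused to the cyclobutane on opposite faces; C3 of each unit bonded to C4 of the other)
Conditions: β-cyclodextrin (1 equiv), H2O, 70 → 5 °C, crystalline inclusion complex collected and dried; hν (350 nm, Pyrex), solid, 20 °C; CHCl3/H2O extraction
Reagents that add atoms: none
Why: Excitation of the coumarin chromophore inside the crystalline 2:2 host–guest lattice should bring about a topochemical [2+2] photocycloaddition between the C3=C4 bonds of the two guests, so that C3–C4′ and C4–C3′ form in one photochemical event; the closest known reaction type is the solid-state photodimerization of coumarins in crystals and in β-cyclodextrin inclusion complexes, for which anti head-to-tail dimers are an established outcome. The only ring closed is the cyclobutane, by intermolecular [2+2] cycloaddition of two alkenes, and both lactone rings pass through unchanged. At each former C3=C4 bond the aryl carbon and the carbonyl carbon end up cis, because the six-membered lactone holds the double bond in the Z geometry and the addition is suprafacial on each alkene. Across each new bond aryl and carbonyl end up trans, and the dimer is head-to-tail, because the two guests' dimethoxybenzo ends sit in opposite cavities of the host barrel, so that only the pyranone C3=C4 edges can overlap, antiparallel, with the two ring systems on opposite faces of the new ring. The step therefore needs head-to-tail over head-to-head regioselectivity and anti over syn diastereoselectivity, both secured by the lattice and by the opposed lactone dipoles of the flat guest, while no enantioselectivity is needed since 2 is centrosymmetric. Irradiation at 350 nm, where 1 absorbs and the saturated dimer does not, should prevent cycloreversion.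

**Step 2**
Reactants: 2 anti head-to-tail dimer
Product: 4 diallyl (1α,2α,3β,4β)-2,4-bis[4,5-dimethoxy-2-(trifluoromethanesulfonyloxy)phenyl]cyclobutane-1,3-dicarboxylate, via bis-phenoxide diallyl ester 3 (not isolated)
Conditions: allyl alcohol (6 equiv), 1,8-diazabicyclo[5.4.0]undec-7-ene (DBU, 2.5 equiv), THF, 0 → 20 °C; then PhNTf2 (2.4 equiv), 20 °C
Reagents that add atoms: allyl alcohol, C=CCO; N-phenylbis(trifluoromethanesulfonimide) (PhNTf2), O=S(=O)(N(c1ccccc1)S(=O)(=O)C(F)(F)F)C(F)(F)F
Why: Amidine-promoted alcoholysis (transesterification) of the two strained aryl-ester lactones by allyl alcohol should give the bis-phenoxide 3, which is capped at once by triflyl transfer from PhNTf2 (O-triflation of a phenoxide) so that it cannot re-lactonize, while the four stereocentres are not touched because DBU at 20 °C does not enolize the cyclobutane esters.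

**Step 3**
Reactants: 4 bis-triflate diallyl ester
Product: 5 (1α,2α,3β,4β)-2,4-bis(3,4-dimethoxyphenyl)cyclobutane-1,3-dicarboxylic acid
Conditions: Pd(OAc)2 (10 mol%), 1,3-bis(diphenylphosphino)propane (dppp, 12 mol%), HCO2H (8 equiv), Et3N (12 equiv), DMF, 20 → 80 °C; aqueous HCl work-up
Reagents that add atoms: none
Why: Formate reduces Pd(OAc)2 to zerovalent palladium, which removes both allyl groups by Tsuji–Trost ionization and hydride capture and, after oxidative addition into the two aryl C–OTf bonds, takes hydride from formate and reductively eliminates the arene C–H bonds (transfer hydrogenolysis of aryl triflates), so that the extra oxygens of the temporary lactones are excised and the diacid is freed without a base strong enough to epimerize it.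

**Step 4**
Reactants: 5 diacid; 6 5,6-dihydropyridin-2(1H)-one (2.1 equiv)
Product: 9 1,1′-{[(1α,2α,3β,4β)-2,4-bis(3,4-dimethoxyphenyl)cyclobutane-1,3-diyl]dicarbonyl}bis(5,6-dihydropyridin-2(1H)-one), via diacid chloride 7 (not isolated), via lithium lactamate 8 (not isolated)
Conditions: (COCl)2, DMF (cat.), CH2Cl2, 0 → 20 °C, evaporate; 6, LiN(SiMe3)2 (2.05 equiv), THF, −78 °C; then 7 in THF, −78 → −40 °C; NH4Cl (aq)
Reagents that add atoms: oxalyl chloride, O=C(Cl)C(=O)Cl (its chlorine is held only in 7, none in 9); LiN(SiMe3)2, [Li]N([Si](C)(C)C)[Si](C)(C)C (its lithium is held only in 8, none in 9)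
Why: Oxalyl chloride with catalytic DMF (Vilsmeier-type activation) should convert the diacid into diacid chloride 7, which acylates the nitrogen of the pre-formed lithium lactamate 8 at −78 °C (imide formation by N-acylation of a lactam anion), and the absence of excess base together with the cold quench should keep the new imide α-centres from epimerizing and leave the lactam C=C bond untouched.

**Compound list**
1 | scoparone (6,7-dimethoxy-2H-chromen-2-one) | COc1cc2ccc(=O)oc2cc1OC | starting material
2 | anti head-to-tail cyclobutane dimer of 1 (centrosymmetric bis-lactone; lactone rings cis-fused, on opposite faces; C3 of each unit bonded to C4 of the other) | O=C1Oc2cc(OC)c(OC)cc2[C@H]3[C@@H]1[C@@H]4c5cc(OC)c(OC)cc5OC(=O)[C@H]34 | intermediate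
3 | diallyl (1α,2α,3β,4β)-2,4-bis(2-hydroxy-4,5-dimethoxyphenyl)cyclobutane-1,3-dicarboxylate (formed as its bis-amidinium phenoxide; each ester cis to the aryl ring it was lactonized with, trans to the other) | COc1cc(O)c(cc1OC)[C@H]2[C@H](C(=O)OCC=C)[C@H](c3cc(OC)c(OC)cc3O)[C@H]2C(=O)OCC=C | intermediate (not isolated)
4 | diallyl (1α,2α,3β,4β)-2,4-bis[4,5-dimethoxy-2-(trifluoromethanesulfonyloxy)phenyl]cyclobutane-1,3-dicarboxylate | COc1cc(OS(=O)(=O)C(F)(F)F)c(cc1OC)[C@H]2[C@H](C(=O)OCC=C)[C@H](c3cc(OC)c(OC)cc3OS(=O)(=O)C(F)(F)F)[C@H]2C(=O)OCC=C | intermediate
5 | (1α,2α,3β,4β)-2,4-bis(3,4-dimethoxyphenyl)cyclobutane-1,3-dicarboxylic acid (aryl groups mutually trans, carboxyl groups mutually trans) | COc1ccc([C@H]2[C@H](C(=O)O)[C@H](c3ccc(OC)c(OC)c3)[C@H]2C(=O)O)cc1OC | intermediate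
6 | 5,6-dihydropyridin-2(1H)-one | O=C1C=CCCN1 | starting material
7 | (1α,2α,3β,4β)-2,4-bis(3,4-dimethoxyphenyl)cyclobutane-1,3-dicarbonyl dichloride | COc1ccc([C@H]2[C@H](C(=O)Cl)[C@H](c3ccc(OC)c(OC)c3)[C@H]2C(=O)Cl)cc1OC | intermediate (not isolated)
8 | lithium salt of 6 (N-lithio-5,6-dihydropyridin-2(1H)-one) | [Li]N1CCC=CC1=O | intermediate (not isolated)
9 | 1,1′-{[(1α,2α,3β,4β)-2,4-bis(3,4-dimethoxyphenyl)cyclobutane-1,3-diyl]dicarbonyl}bis(5,6-dihydropyridin-2(1H)-one) (each acyl group cis to one neighbouring aryl group and trans to the other) | COc1ccc([C@H]2[C@H](C(=O)N3CCC=CC3=O)[C@H](c3ccc(OC)c(OC)c3)[C@H]2C(=O)N2CCC=CC2=O)cc1OC | target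

**Total step count:** 4.
**Longest linear sequence:** 4 steps (1 → 2 → 4 → 5 → 9); 6 is bought.

**Steps most likely to fail**

Step 1. The two guests may pack head-to-head, fully stacked (syn) or too far apart in the host lattice, so that the wrong dimers or unchanged monomer result. The fallback makes the same ring through its other two bonds, with known topochemistry. It does not set out from a numbered compound of the route: commercial (E)-3,4-dimethoxycinnamic acid F1 takes the place of compound 1, and the fallback comes back to the route at compound 5. Crystalline F1, in which the acid molecules stack head-to-tail across inversion centres, is irradiated as a powder (λ > 300 nm, 20 °C, periodic mixing). The topochemical [2+2] photodimerization should give 5 directly, now by forming the two ring bonds across which aryl and carboxyl are cis, while the trans pairs come from the E double bonds. Steps 2 and 3 are then not needed.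

Step 2. Re-closure of the lactone with loss of allyl alcohol may compete with triflyl transfer and leave half-opened material. The fallback sets out from compound 2 and comes back to the route at compound 4. The lactones are opened irreversibly with KOH (2.0 equiv, THF–H2O, 0 °C) to the bis-phenol diacid F2, kept as its dipotassium dicarboxylate and never acidified. After freeze-drying, the carboxylates alone are alkylated with allyl bromide in DMF (20 °C) to give 3, here isolated as the neutral bis-phenol. Triflation with PhNTf2 and Et3N in CH2Cl2 then gives 4.

Step 3. After the fast deallylation, oxidative addition into the electron-rich, ortho-substituted aryl triflates may stall, or the catalyst may deposit as palladium black, leaving one or both C–O bonds in place. The fallback sets out from compound 4 and comes back to the route at compound 5, and it separates the two events. Pd(PPh3)4 with morpholine (THF, 20 °C) removes only the allyl groups (allyl transfer to the amine) and gives the bis-triflate diacid F3. With no alkene left, the aryl triflates are then hydrogenolysed heterogeneously (H2, 1 atm, Pd/C, Et3N, MeOH, 20 °C) to give 5.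

**Further compounds**
F1 | step 1 | (E)-3,4-dimethoxycinnamic acid (bought; entry point of the fallback) | COc1ccc(/C=C/C(=O)O)cc1OC
F2 | step 2 | (1α,2α,3β,4β)-2,4-bis(2-hydroxy-4,5-dimethoxyphenyl)cyclobutane-1,3-dicarboxylic acid (handled as its dipotassium salt) | COc1cc(O)c(cc1OC)[C@H]2[C@H](C(=O)O)[C@H](c3cc(OC)c(OC)cc3O)[C@H]2C(=O)O
F3 | step 3 | (1α,2α,3β,4β)-2,4-bis[4,5-dimethoxy-2-(trifluoromethanesulfonyloxy)phenyl]cyclobutane-1,3-dicarboxylic acid | COc1cc(OS(=O)(=O)C(F)(F)F)c(cc1OC)[C@H]2[C@H](C(=O)O)[C@H](c3cc(OC)c(OC)cc3OS(=O)(=O)C(F)(F)F)[C@H]2C(=O)O
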